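Readings and results are calculated for substances that don't exist, noise included.

The ratio to watch when repeating this run is the exposure gained in the first minute over the exposure gained in an equal later minute.

| flask | left-handed substrate | right-handed substrate | coupling partner | free catalyst | racemization catalyst | remark | time |
|---|---|---|---|---|---|---|---|
| delta | 0.26 M | 0.26 M | 2 equiv | 2.8 mol% | 1 mol% | the very flask that is asked about, followed so far |  |
| flask | 0.26 M | 0.26 M | 2.00 equiv | 2.8 mol% | 1 mol% |  | 4.0 min |

delta run (percent of the left-handed substrate and right-handed substrate together charged)

| time / min | left-handed product / % |
|---|---|
| 0.200 | 9.0 |
| 0.667 | 23.4 |
| 1.00 | 28.6 |
| 1.50 | 34.5 |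
| 2.50 | 40.0 |

(each reading ± 0.5 percentage points)

- free catalyst is single-handed; left-handed substrate and right-handed substrate are mirror images of each other, charged as a racemate, each of them at the stated concentration
- left-handed product taken out counts as made
- the earlier runs were read with a standard deviation of 0.5 percentage points
- what may be going on: coupling partner + free catalyst + left-handed substrate -> free catalyst + left-handed product; coupling partner + free catalyst + right-handed substrate -> free catalyst + right-handed product; left-handed substrate + racemization catalyst <-> right-handed substrate + racemization catalyst; coupling partner -> decomposed reagent
- "the catalyst" is free catalyst with its forms; racemization catalyst is a second catalyst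
- additions bring no volume worth counting

- west: at 4.0 min add free catalyst, 100% of the amount charged, then wait 2.0 min
- south-west: at 4.0 min add coupling partner, 50.0% of the amount charged, then wait 2.0 min
- east: at 4.0 min take out 90% of the left-handed product then present, then wait 2.0 min
- north-west: change nothing and wait 2.0 min more

1. left-handed product, in percent of the left-handed substrate and right-handed substrate together first charged, at 4.0 min
2. the option that brings most further left-handed product ("none" if no option brings more than 2 percentage points) (west / south-west / east / north-west / none)
3. left-handed product present, with what was taken out counted in, in percent of the left-handed substrate and right-handed substrate together first charged, after east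
4. left-handed product present, with what was taken out counted in, in percent of the left-handed substrate and right-handed substrate together first charged, after north-west

Exposure is ln(s/(s − P)), where s = 0.5 is the left-handed substrate's fraction of the charge and P is the left-handed product's fraction. It counts first-order lifetimes given to left-handed substrate that nothing refills. I assume the rate follows free catalyst times coupling partner and that the partner dies exponentially at rate λ. The rate then integrates to:

E(t) = E∞ (1 − exp(−λt))

Ratio of the windows from zero and from 1.50 min: 1.94

λ = 0.441 /min

E∞ = 2.38

This E∞ is the total exposure a charge of coupling partner delivers.

The ladder has three rungs. The partner's die-away time is 2.27 min, shorter than the 4.0 min of the look. Left-handed substrate starts with a lifetime of 1.01 min, shorter than that die-away time. So the product climbs first, and by the look the drive has faded. The readings give no rung for the racemization catalyst.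

My reckoning for this flask gives 43.0% at 4.0 min. Waiting buys 0.239 of exposure, worth 1.5 percentage points, less than the margin. Taking product out changes no term. Doubling the catalyst buys 0.478, while the fresh partner buys more: 0.697, or 3.5 points. So I choose south-west.

The forecast says 44% (from 42.5% to 47%), 45.7% after east and 45.5% after north-west, a little above mine, and “So south-west is best.”

The flask gives 43.9%, south-west as best with 14 points, and 45.0% after east and 45.0% after north-west.

    coupling partner + free catalyst + left-handed substrate → free catalyst + left-handed product (k = 5.00 /M²/s)
    coupling partner + free catalyst + right-handed substrate → free catalyst + right-handed product (k = 0.440 /M²/s)
    left-handed substrate + racemization catalyst ⇌ right-handed substrate + racemization catalyst, rate k3*[racemization catalyst]*[left-handed substrate] forward; the back reaction follows from the equilibrium constant (k = 17.0 /M/s)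
    coupling partner → decomposed reagent (k = 0.00730 /s)

South-west brings 14 points against my reckoned 3.5 points, so the plateau is not the left-handed share: the falling level of coupling partner is the main reason that left-handed product stands at 43.9% at 4.0 min and not at 81.3%. At 4.00 min left-handed substrate still stands at 25.9%, with 3.81% of the coupling partner left, and with racemization struck out the gain is 6.8 points. Spread over both hands of the substrate, E∞ gives:

15 points

The forecast's range is left behind by 1.72 equiv or 2.31 equiv of partner, where the answer to "now" has moved 5 points.

With 0.7 mol% of free catalyst, exposure at 4.0 min scales to 0.493, giving 19.5% left-handed product. The computed neighbour gives 19.5%.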